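## Retrosynthetic overview

- C7=C8 (exocyclic E-alkene): aldol condensation of a 2-bromo-4-acetoxy-4-octenylcyclopentenone with methyl (5E)-7-oxohept-5-enoate, itself made by cross-metathesis.
- C12–OAc (the only stereocentre): key step, an enantioconvergent palladium-catalysed allylic C–O substitution of a racemic tertiary carbonate by acetate.
- C10–Br: nucleophilic epoxidation of the enone, then HBr, so that no electrophilic bromine meets the chain Z-alkene.
- Only ring (the cyclopentenone): Piancatelli rearrangement of a 5-octenylfurfuryl alcohol, which comes from furfuryl alcohol and (2Z)-1-bromooct-2-ene.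

Assumption: the (R,R) ligand is taken to favour the (S)-acetate by analogy with secondary 4-acyloxycyclopentenones; if the sense proves opposite, the (S,S) ligand is used with no other change.

## Route

Step 1
Reactants: 1 (2Z)-oct-2-en-1-ol
Product: 2 (2Z)-1-bromooct-2-ene
Conditions: PBr3 (0.4 equiv), pyridine (cat.), Et2O, −10 °C
Reagents that add atoms: phosphorus tribromide, BrP(Br)Br
Why: Low-temperature bromination of a primary allylic alcohol with PBr3 is a direct SN2-type substitution that proceeds without allylic transposition and keeps the Z geometry.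

Step 2
Reactants: 3 furan-2-ylmethanol (furfuryl alcohol); 2 (2Z)-1-bromooct-2-ene
Product: 5 {5-[(2Z)-oct-2-en-1-yl]furan-2-yl}methanol, via lithium (5-lithiofuran-2-yl)methanolate 4 (not isolated)
Conditions: n-BuLi (2.1 equiv), TMEDA, THF, −78 → 0 °C; then 2, −78 → 23 °C; H2O
Reagents that add atoms: none
Why: Double deprotonation (O–H, then the furan C5–H) gives a dianion whose carbon centre alkylates the primary allylic bromide by SN2 substitution (furyllithium alkylation) much faster than the alkoxide does, so no protecting group is needed and the Z-alkene is untouched.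

Step 3
Reactants: 5 {5-[(2Z)-oct-2-en-1-yl]furan-2-yl}methanol
Product: 6 (±)-4-hydroxy-4-[(2Z)-oct-2-en-1-yl]cyclopent-2-en-1-one
Conditions: H2O/1,4-dioxane (2:1), NaH2PO4/H3PO4 buffer (pH 4), microwave, 160 °C, 20 min
Reagents that add atoms: water, O
Why: Piancatelli rearrangement (ionisation of the furfuryl alcohol, addition of water at the substituted furan C5, ring opening and conrotatory 4π electrocyclisation) gives the 4-hydroxy-4-alkylcyclopentenone, as known for 5-substituted primary furfuryl alcohols in hot water; the carbinol centre is racemic here and is fixed in step 7.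

Step 4
Reactants: 6 (±)-4-hydroxy-4-[(2Z)-oct-2-en-1-yl]cyclopent-2-en-1-one
Product: 7 (±)-4-hydroxy-4-[(2Z)-oct-2-en-1-yl]-6-oxabicyclo[3.1.0]hexan-2-one (epoxide diastereomers)
Conditions: 30% aq. H2O2 (3 equiv), NaOH (0.2 equiv), MeOH, 0 °C
Reagents that add atoms: hydrogen peroxide, OO
Why: Weitz–Scheffer nucleophilic epoxidation attacks only the electron-poor enone, so the isolated Z-alkene is left alone; the epoxide diastereomers converge in step 5.

Step 5
Reactants: 7 (±)-4-hydroxy-4-[(2Z)-oct-2-en-1-yl]-6-oxabicyclo[3.1.0]hexan-2-one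
Product: 9 (±)-2-bromo-4-hydroxy-4-[(2Z)-oct-2-en-1-yl]cyclopent-2-en-1-one, via bromohydrin 8 (not isolated)
Conditions: 48% aq. HBr (1.5 equiv), acetone, 0 → 23 °C
Reagents that add atoms: hydrogen bromide, Br
Why: Bromide opens the α,β-epoxy ketone at the α-carbon and the β-hydroxy ketone 8 loses water under the same acid (epoxy ketone to α-haloenone conversion), which installs the vinyl bromide without electrophilic bromine; the tertiary alcohol cannot eliminate because that would give a cyclopentadienone.

Step 6
Reactants: 9 (±)-2-bromo-4-hydroxy-4-[(2Z)-oct-2-en-1-yl]cyclopent-2-en-1-one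
Product: 11 (±)-3-bromo-1-[(2Z)-oct-2-en-1-yl]-4-oxocyclopent-2-en-1-yl tert-butyl carbonate, via lithium alkoxide 10 (not isolated)
Conditions: LiN(SiMe3)2 (1.05 equiv), THF, −78 °C; Boc2O (1.3 equiv), −78 → 0 °C; H2O
Reagents that add atoms: di-tert-butyl dicarbonate, CC(C)(C)OC(=O)OC(=O)OC(C)(C)C
Why: The O–H is deprotonated first and the tertiary lithium alkoxide is acylated by Boc2O (carbonate formation) at a temperature where retro-aldol opening of the β-hydroxy ketone does not compete.

Step 7
Reactants: 11 (±)-3-bromo-1-[(2Z)-oct-2-en-1-yl]-4-oxocyclopent-2-en-1-yl tert-butyl carbonate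
Product: 12 (1S)-3-bromo-1-[(2Z)-oct-2-en-1-yl]-4-oxocyclopent-2-en-1-yl acetate
Conditions: Pd2(dba)3·CHCl3 (2.5 mol %), (R,R)-DACH-phenyl Trost ligand (7.5 mol %), AcOH (1.5 equiv), Bu4NCl (30 mol %), CH2Cl2 (0.05 M), 0 → 23 °C
Reagents that add atoms: acetic acid, CC(=O)O
Why: Proposed new method: zerovalent palladium ionises the tertiary allylic carbonate anti to the leaving group (irreversibly, through loss of CO2 and tert-butoxide, which deprotonates AcOH) to give two diastereomeric cationic η3-oxocyclopentenyl palladium species that are also palladium dienolates and can exchange faces through the O-bound form (helped by chloride and by the low acetate concentration), while the chiral pocket lets acetate attack, outer-sphere and anti to palladium, only the species that leads to the (S)-acetate, and only at the alkyl-bearing terminus because attack there restores the conjugated bromoenone; the closest known reaction types are the palladium-catalysed kinetic resolution of secondary 4-(Boc-oxy)cyclopent-2-enones with carboxylic acids and the dynamic kinetic asymmetric substitution of γ-acyloxybutenolides (Tsuji–Trost manifold), neither shown for a tertiary centre or a 2-bromo substrate, and this step forms the tertiary C–O bond and sets the only stereocentre (S here, R in the target after the CIP priority change on olefination).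

Step 8
Reactants: 13 methyl hex-5-enoate; 14 (2E)-but-2-enal
Product: 15 methyl (5E)-7-oxohept-5-enoate
Conditions: second-generation Hoveyda–Grubbs catalyst [RuCl2(H2IMes)(=CH-C6H4-2-O-i-Pr)] (2 mol %), 14 (5 equiv), CH2Cl2, 40 °C
Reagents that add atoms: none
Why: Olefin cross-metathesis of a terminal alkene with an electron-poor enal used in excess gives the E-enal under thermodynamic control with loss of propene.

Step 9
Reactants: 12 (1S)-3-bromo-1-[(2Z)-oct-2-en-1-yl]-4-oxocyclopent-2-en-1-yl acetate; 15 methyl (5E)-7-oxohept-5-enoate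
Product: 19 methyl (5E,7E)-7-{(2R)-2-acetoxy-4-bromo-2-[(2Z)-oct-2-en-1-yl]-5-oxocyclopent-3-en-1-ylidene}hept-5-enoate, via lithium enolate 16 (not isolated), via lithium aldolate 17 (not isolated), via aldol mesylate 18 (not isolated)
Conditions: LiN(SiMe3)2 (1.05 equiv), THF, −78 °C, 15 min; 15 (1.3 equiv), −78 °C; MsCl (1.5 equiv) then Et3N (5 equiv), −78 → 0 °C
Reagents that add atoms: none
Why: Kinetic deprotonation at the only enolisable ring CH2, aldol addition to the aldehyde, mesylation and E1cB elimination (aldol condensation) give mainly the E exocyclic alkene with the 5E and 14Z alkenes carried through, while loss of the tertiary acetate from the enolate would give an antiaromatic cyclopentadienone and so does not compete at −78 °C; the quaternary stereocentre is not touched.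

## Compound list

1 | (2Z)-oct-2-en-1-ol | CCCCC/C=C\CO | starting material
2 | (2Z)-1-bromooct-2-ene | CCCCC/C=C\CBr | intermediate
3 | furan-2-ylmethanol (furfuryl alcohol) | OCc1ccco1 | starting material
4 | lithium (5-lithiofuran-2-yl)methanolate | [Li]OCc1ccc([Li])o1 | intermediate (not isolated)
5 | {5-[(2Z)-oct-2-en-1-yl]furan-2-yl}methanol | CCCCC/C=C\Cc1ccc(CO)o1 | intermediate
6 | (±)-4-hydroxy-4-[(2Z)-oct-2-en-1-yl]cyclopent-2-en-1-one | CCCCC/C=C\CC1(O)C=CC(=O)C1 | intermediate
7 | (±)-4-hydroxy-4-[(2Z)-oct-2-en-1-yl]-6-oxabicyclo[3.1.0]hexan-2-one, epoxide diastereomers | CCCCC/C=C\CC1(O)C2OC2C(=O)C1 | intermediate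
8 | (±)-2-bromo-3,4-dihydroxy-4-[(2Z)-oct-2-en-1-yl]cyclopentan-1-one, diastereomers | CCCCC/C=C\CC1(O)C(O)C(Br)C(=O)C1 | intermediate (not isolated)
9 | (±)-2-bromo-4-hydroxy-4-[(2Z)-oct-2-en-1-yl]cyclopent-2-en-1-one | CCCCC/C=C\CC1(O)C=C(Br)C(=O)C1 | intermediate
10 | lithium alkoxide of 9 | CCCCC/C=C\CC1(O[Li])C=C(Br)C(=O)C1 | intermediate (not isolated)
11 | (±)-3-bromo-1-[(2Z)-oct-2-en-1-yl]-4-oxocyclopent-2-en-1-yl tert-butyl carbonate | CCCCC/C=C\CC1(OC(=O)OC(C)(C)C)C=C(Br)C(=O)C1 | intermediate
12 | (1S)-3-bromo-1-[(2Z)-oct-2-en-1-yl]-4-oxocyclopent-2-en-1-yl acetate | CCCCC/C=C\C[C@@]1(OC(C)=O)C=C(Br)C(=O)C1 | intermediate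
13 | methyl hex-5-enoate | C=CCCCC(=O)OC | starting material
14 | (2E)-but-2-enal (crotonaldehyde) | C/C=C/C=O | starting material
15 | methyl (5E)-7-oxohept-5-enoate | O=C/C=C/CCCC(=O)OC | intermediate
16 | lithium enolate of 12 (S at the acetoxy carbon) | CCCCC/C=C\C[C@@]1(OC(C)=O)C=C(Br)C(O[Li])=C1 | intermediate (not isolated)
17 | lithium aldolate: methyl (5E)-7-{(2S)-2-acetoxy-4-bromo-2-[(2Z)-oct-2-en-1-yl]-5-oxocyclopent-3-en-1-yl}-7-(lithiooxy)hept-5-enoate, diastereomers at the two new centres | CCCCC/C=C\C[C@@]1(OC(C)=O)C=C(Br)C(=O)C1C(O[Li])/C=C/CCCC(=O)OC | intermediate (not isolated)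
18 | aldol mesylate: methyl (5E)-7-{(2S)-2-acetoxy-4-bromo-2-[(2Z)-oct-2-en-1-yl]-5-oxocyclopent-3-en-1-yl}-7-(methanesulfonyloxy)hept-5-enoate, diastereomers | CCCCC/C=C\C[C@@]1(OC(C)=O)C=C(Br)C(=O)C1C(OS(C)(=O)=O)/C=C/CCCC(=O)OC | intermediate (not isolated)
19 | methyl (5E,7E)-7-{(2R)-2-acetoxy-4-bromo-2-[(2Z)-oct-2-en-1-yl]-5-oxocyclopent-3-en-1-ylidene}hept-5-enoate | CCCCC/C=C\C[C@@]1(OC(C)=O)C=C(Br)C(=O)/C1=C/C=C/CCCC(=O)OC | target

## Step count and risks

Total: 9 steps. Longest linear sequence: 8 steps (1, 2, 3, 4, 5, 6, 7, 9); step 8 is a one-step side branch.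

**Step 7 (proposed new method).** Three things can go wrong.
- The two palladium allyl species may not exchange faces fast enough, so the step runs only as a kinetic resolution with at most 50% yield.
- The allyl cation has an acidic, doubly allylic CH2 next to it and may lose a proton to give a 4-octenylidene dienone.
- Zerovalent palladium may insert into the C–Br bond.

The fallback uses known chemistry and sets out from 9. Acetylation (Ac2O, DMAP, Et3N, CH2Cl2, 23 °C) gives the racemic acetate (±)-3-bromo-1-[(2Z)-oct-2-en-1-yl]-4-oxocyclopent-2-en-1-yl acetate F1. Preparative supercritical-fluid chromatography on an amylose tris(3,5-dimethylphenylcarbamate) phase resolves it. The (1S) enantiomer is 12, where the route resumes, and the enantiomer (1R)-3-bromo-1-[(2Z)-oct-2-en-1-yl]-4-oxocyclopent-2-en-1-yl acetate F2 is set aside.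

**Step 9.** The lithium enolate carries a β-acetoxy group and an α-bromoenone, the aldehyde is enolisable, and the elimination may give some 7Z isomer. The fallback replaces the basic enolate by a neutral silyl enol ether and sets out from 12. Me3SiOTf and Et3N in CH2Cl2 at −78 °C give the silyl dienol ether (1S)-3-bromo-1-[(2Z)-oct-2-en-1-yl]-4-[(trimethylsilyl)oxy]cyclopenta-2,4-dien-1-yl acetate F3. Mukaiyama aldol addition to 15 (BF3·OEt2, CH2Cl2, −78 °C, aqueous work-up) gives the β-hydroxy ketone methyl (5E)-7-{(2S)-2-acetoxy-4-bromo-2-[(2Z)-oct-2-en-1-yl]-5-oxocyclopent-3-en-1-yl}-7-hydroxyhept-5-enoate F4. MsCl and Et3N in CH2Cl2 at 0 °C then take F4 back into the route at 18 and on to 19.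

**Step 3.** A primary furfuryl alcohol ionises reluctantly, the substrate is lipophilic, and furan polymerisation competes. The fallback builds the ring from cyclopentadiene instead of furan and sets out from 2. NaC5H5 in THF (−78 → 0 °C) gives 1-[(2Z)-oct-2-en-1-yl]cyclopenta-1,3-diene F5, together with some 2-substituted isomer. Photo-oxygenation (O2, tetraphenylporphyrin, visible light, CH2Cl2, −40 °C; singlet-oxygen [4+2] cycloaddition) gives the endoperoxide 1-[(2Z)-oct-2-en-1-yl]-2,3-dioxabicyclo[2.2.1]hept-5-ene F6. Et3N (Kornblum–DeLaMare rearrangement) opens F6 to 6, where the route resumes; regioisomeric hydroxy enones from the 2-substituted diene are removed by chromatography.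

Further compounds
F1 | step 7 | (±)-3-bromo-1-[(2Z)-oct-2-en-1-yl]-4-oxocyclopent-2-en-1-yl acetate | CCCCC/C=C\CC1(OC(C)=O)C=C(Br)C(=O)C1
F2 | step 7 | (1R)-3-bromo-1-[(2Z)-oct-2-en-1-yl]-4-oxocyclopent-2-en-1-yl acetate | CCCCC/C=C\C[C@]1(OC(C)=O)C=C(Br)C(=O)C1
F3 | step 9 | (1S)-3-bromo-1-[(2Z)-oct-2-en-1-yl]-4-[(trimethylsilyl)oxy]cyclopenta-2,4-dien-1-yl acetate | CCCCC/C=C\C[C@@]1(OC(C)=O)C=C(Br)C(O[Si](C)(C)C)=C1
F4 | step 9 | methyl (5E)-7-{(2S)-2-acetoxy-4-bromo-2-[(2Z)-oct-2-en-1-yl]-5-oxocyclopent-3-en-1-yl}-7-hydroxyhept-5-enoate, diastereomers | CCCCC/C=C\C[C@@]1(OC(C)=O)C=C(Br)C(=O)C1C(O)/C=C/CCCC(=O)OC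
F5 | step 3 | 1-[(2Z)-oct-2-en-1-yl]cyclopenta-1,3-diene | CCCCC/C=C\CC1=CC=CC1
F6 | step 3 | (±)-1-[(2Z)-oct-2-en-1-yl]-2,3-dioxabicyclo[2.2.1]hept-5-ene | CCCCC/C=C\CC12OOC(C=C1)C2
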